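## Retrosynthetic overview

1. Ring A is the cyclohexadienone ring (C1 ring C=O, C2 butanoyl-bearing, C3 C–OH, C4 CMe2, C5 C–OH, C6 CH2-bearing); ring B is the benzene ring. Last disconnection: CH2–C6, giving butyrylfilicinic acid 10 and the phenolic Mannich base 17 (ortho-quinone methide Michael addition).
2. Ring A is made in one pot from two open-chain diketide units. C3–C4 comes from γ-acylation of the dianion of methyl 4-methyl-3-oxopentanoate with a 3-oxohexanoyl thioester, and C1–C2 from Claisen ring closure of the resulting tetraketide. This copies the chain extension and Claisen cyclization by which acylphloroglucinols are presumed to arise.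
3. Enabling feature: ring A is a tetraketide (C1, C3, C5 and the butanoyl C=O at carbonyl level, alternating with C2, C4, C6). Its quaternary C4 cannot enolise, so the open chain has no aromatic aldol or 2-pyrone outlet and only the C2-to-C1 Claisen closure ends in a stable β-triketone enolate.
4. Ring B comes from 5-methoxybenzene-1,3-diol. Symmetry and two directed ortho-lithiations place CH2NMe2 between the two protected hydroxyls and butanoyl between OMOM and OMe.
5. Ring order: ring B is bought, ring A is closed in step 3, and the halves are joined in step 8.

Key step: step 3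

Remark: the target has no stereogenic element. It and all filicinic compounds are written in the enol tautomer of the given SMILES.

## Route

Step 1
Reactants: 1 2,2-dimethyl-1,3-dioxane-4,6-dione (Meldrum's acid); 2 butanoyl chloride
Product: 3 5-(1-hydroxybutylidene)-2,2-dimethyl-1,3-dioxane-4,6-dione
Conditions: pyridine (2 equiv), CH2Cl2, 0 °C to rt; dilute HCl wash
Reagents that add atoms: none
Why: C-acylation of the strongly acidic Meldrum's acid by the acid chloride should give the chelated enol of the acyl Meldrum's acid, a standard acylketene precursor.

Step 2
Reactants: 3 5-(1-hydroxybutylidene)-2,2-dimethyl-1,3-dioxane-4,6-dione; 4 benzenethiol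
Product: 6 S-phenyl 3-oxohexanethioate, via butanoylketene 5 (not isolated)
Conditions: toluene, 110 °C
Reagents that add atoms: none
Why: Thermal cycloreversion of the acyl Meldrum's acid (loss of acetone and CO2) should give acylketene 5, which adds the thiol to give the β-keto thioester (acylketene trapping).

Step 3
Reactants: 7 methyl 4-methyl-3-oxopentanoate; 6 S-phenyl 3-oxohexanethioate
Product: 10 butyrylfilicinic acid (2-butanoyl-3,5-dihydroxy-4,4-dimethylcyclohexa-2,5-dien-1-one), via dilithium dienediolate 8 (not isolated), via open-chain triketo ester 9 (not isolated)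
Conditions: 7, LiN(iPr)2 (2.1 equiv), THF, -78 to 0 °C; lithium enolate of 6 (from 6 and LiN(iPr)2, 1.0 equiv, THF, -78 °C) added at -78 °C, then to rt; MeOH, 60 °C; aq. HCl
Reagents that add atoms: none
Why: Double deprotonation of 7 gives dienediolate 8, whose γ-carbon (the isobutyryl methine, the future C4) is the most basic and most nucleophilic site; it should be C-acylated by thioester 6, which is used as its lithium enolate so that no proton is passed to 8, and this makes the C3–C4 bond and tetraketide 9 as its bis-enolate (direct addition–elimination, or loss of thiophenolate to the acylketene and capture, would lead to the same adduct). On addition of methanol the bis-enolate equilibrates with the mono-enolate in which the 1,3-diketone carbon (future C2) attacks the non-enolised methyl ester carbon (C1) in a 6-exo-trig Claisen (Dieckmann-type) closure of ring A with loss of methoxide, and deprotonation of the β-triketone formed should make the closure irreversible. The closest known reaction types are the γ-acylation of β-keto ester dianions (Claisen condensation) and the biomimetic Claisen cyclization of 3,5,7-triketo esters to acylphloroglucinols, the laboratory counterpart of the polyketide synthase ring closure. No stereocentre is formed. The step needs γ- over α-acylation, secured by the dianion, and C2-to-C1 Claisen closure over aldol closure (C6 onto the butanoyl C=O) or enol-lactone formation, secured by the quaternary C4, which denies both alternatives an aromatic sink while the gem-dimethyl group favours cyclization (Thorpe–Ingold effect).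

Step 4
Reactants: 11 5-methoxybenzene-1,3-diol
Product: 12 1-methoxy-3,5-bis(methoxymethoxy)benzene
Conditions: NaH, MOMCl, DMF, 0 °C to rt
Reagents that add atoms: chloromethyl methyl ether, COCCl
Why: O-alkylation of the bis-phenoxide with the reactive α-chloro ether (MOM protection) should mask both hydroxyls and install two strong directing groups for lithiation.

Step 5
Reactants: 12 1-methoxy-3,5-bis(methoxymethoxy)benzene
Product: 14 1-[4-methoxy-2,6-bis(methoxymethoxy)phenyl]-N,N-dimethylmethanamine, via aryllithium 13 (not isolated)
Conditions: n-BuLi, TMEDA, THF, 0 °C; then CH2=NMe2+ I-, -78 °C to rt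
Reagents that add atoms: dimethylmethyleneiminium iodide, C=[N+](C)C.[I-]
Why: Directed ortho-metalation should occur at the C–H flanked by the two OMOM groups (doubly coordinated, and OMOM outranks OMe as directing group), and the aryllithium should add to the iminium salt (Mannich-type aminomethylation).

Step 6
Reactants: 14 1-[4-methoxy-2,6-bis(methoxymethoxy)phenyl]-N,N-dimethylmethanamine
Product: 16 1-{3-[(dimethylamino)methyl]-6-methoxy-2,4-bis(methoxymethoxy)phenyl}butan-1-one, via aryllithium 15 (not isolated)
Conditions: n-BuLi, THF, -20 to 0 °C; then N-methoxy-N-methylbutanamide, -78 to 0 °C; H2O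
Reagents that add atoms: N-methoxy-N-methylbutanamide, CCCC(=O)N(C)OC
Why: A second directed ortho-metalation can only take one of the two equivalent C–H positions between OMOM and OMe, and acylation of the aryllithium with the N-methoxy-N-methylamide (Weinreb ketone synthesis) should stop at the ketone.

Step 7
Reactants: 16 1-{3-[(dimethylamino)methyl]-6-methoxy-2,4-bis(methoxymethoxy)phenyl}butan-1-one
Product: 17 1-{3-[(dimethylamino)methyl]-2,4-dihydroxy-6-methoxyphenyl}butan-1-one
Conditions: HCl (3 M in MeOH), rt; then aq. NaHCO3
Reagents that add atoms: none
Why: Acid-catalysed acetal exchange with methanol (MOM cleavage) should free both phenols while the protonated benzylic amine stays in place, and NaHCO3 then releases the free Mannich base.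

Step 8
Reactants: 17 1-{3-[(dimethylamino)methyl]-2,4-dihydroxy-6-methoxyphenyl}butan-1-one; 10 butyrylfilicinic acid
Product: 19 2-butanoyl-6-[(3-butanoyl-2,6-dihydroxy-4-methoxyphenyl)methyl]-3,5-dihydroxy-4,4-dimethylcyclohexa-2,5-dien-1-one (the target), via ortho-quinone methide 18 (not isolated)
Conditions: 10 (1.5 equiv), 1,4-dioxane, 90 °C
Reagents that add atoms: none
Why: Proton transfer from the acidic triketone 10 to the amine and thermal loss of dimethylamine should give ortho-quinone methide 18, which is captured at its exocyclic CH2 by the only nucleophilic carbon of 10, the unsubstituted C6 (Michael addition with rearomatisation of ring B, the alkylation of a 1,3-dicarbonyl by a phenolic Mannich base).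

## Compound list

1 | 2,2-dimethyl-1,3-dioxane-4,6-dione (Meldrum's acid) | CC1(C)OC(=O)CC(=O)O1 | starting material
2 | butanoyl chloride | CCCC(Cl)=O | starting material
3 | 5-(1-hydroxybutylidene)-2,2-dimethyl-1,3-dioxane-4,6-dione | CCCC(O)=C1C(=O)OC(C)(C)OC1=O | intermediate
4 | benzenethiol | Sc1ccccc1 | starting material
5 | butanoylketene (3-oxohex-1-en-1-one) | CCCC(=O)C=C=O | intermediate
6 | S-phenyl 3-oxohexanethioate | CCCC(=O)CC(=O)Sc1ccccc1 | intermediate
7 | methyl 4-methyl-3-oxopentanoate | COC(=O)CC(=O)C(C)C | starting material
8 | dilithium 1-methoxy-4-methylpenta-1,3-diene-1,3-diolate (dianion of 7) | [Li+].[Li+].COC([O-])=CC([O-])=C(C)C | intermediate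
9 | methyl 4,4-dimethyl-3,5,7-trioxodecanoate (formed as its lithium bis-enolate) | CCCC(=O)CC(=O)C(C)(C)C(=O)CC(=O)OC | intermediate
10 | butyrylfilicinic acid (2-butanoyl-3,5-dihydroxy-4,4-dimethylcyclohexa-2,5-dien-1-one) | CCCC(=O)C1=C(O)C(C)(C)C(O)=CC1=O | intermediate
11 | 5-methoxybenzene-1,3-diol | COc1cc(O)cc(O)c1 | starting material
12 | 1-methoxy-3,5-bis(methoxymethoxy)benzene | COCOc1cc(OC)cc(OCOC)c1 | intermediate
13 | [4-methoxy-2,6-bis(methoxymethoxy)phenyl]lithium | [Li]c1c(OCOC)cc(OC)cc1OCOC | intermediate
14 | 1-[4-methoxy-2,6-bis(methoxymethoxy)phenyl]-N,N-dimethylmethanamine | CN(C)Cc1c(OCOC)cc(OC)cc1OCOC | intermediate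
15 | {3-[(dimethylamino)methyl]-6-methoxy-2,4-bis(methoxymethoxy)phenyl}lithium | [Li]c1c(OC)cc(OCOC)c(CN(C)C)c1OCOC | intermediate
16 | 1-{3-[(dimethylamino)methyl]-6-methoxy-2,4-bis(methoxymethoxy)phenyl}butan-1-one | CCCC(=O)c1c(OC)cc(OCOC)c(CN(C)C)c1OCOC | intermediate
17 | 1-{3-[(dimethylamino)methyl]-2,4-dihydroxy-6-methoxyphenyl}butan-1-one | CCCC(=O)c1c(OC)cc(O)c(CN(C)C)c1O | intermediate
18 | 2-butanoyl-5-hydroxy-3-methoxy-6-methylidenecyclohexa-2,4-dien-1-one (ortho-quinone methide) | CCCC(=O)C1=C(OC)C=C(O)C(=C)C1=O | intermediate
19 | 2-butanoyl-6-[(3-butanoyl-2,6-dihydroxy-4-methoxyphenyl)methyl]-3,5-dihydroxy-4,4-dimethylcyclohexa-2,5-dien-1-one | CCCC(=O)C1=C(O)C(C)(C)C(O)=C(Cc2c(O)cc(OC)c(C(=O)CCC)c2O)C1=O | target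

## Step count and risks

Total steps: 8. Longest linear sequence: 5 steps (steps 4 to 8, from 11); the ring A branch is 4 steps (1, 2, 3, 8).

Steps most likely to fail:

Step 3. What may go wrong: acylation at the enolate oxygen instead of the hindered methine carbon, proton transfer that quenches the dianion, or retro-Claisen cleavage of the non-enolisable 1,3-dicarbonyl unit before ring closure. The fallback gives up the de novo ring construction and uses known arene chemistry. It sets out from 2: Friedel–Crafts acylation of benzene-1,3,5-triol with 2 (AlCl3, nitrobenzene–CH2Cl2) should give 1-(2,4,6-trihydroxyphenyl)butan-1-one F1. Geminal C-methylation of F1 (iodomethane, NaOMe, MeOH, 0 °C to rt), with chromatographic removal of under- and over-methylated material, then comes back to the route at 10.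

Step 8. What may go wrong: thermal scrambling of the methylene bridge (retro-Michael and exchange toward the symmetrical dimer of 10), self-condensation of the quinone methide, or cyclodehydration of the adduct on prolonged heating. The fallback replaces thermal amine loss by a charged leaving group and a preformed enolate at low temperature. It sets out from 17: N-methylation with iodomethane (acetone, rt) should give [3-butanoyl-2,6-dihydroxy-4-methoxyphenyl]methyl-trimethylammonium iodide F2. Treating F2 with 10 and NaHCO3 in MeCN–H2O at 0 °C to rt should release the quinone methide by base-induced loss of trimethylamine in the presence of the enolate of 10, and this comes back to the route at 19.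

Step 6. What may go wrong: benzylic (lateral) lithiation in place of ring metalation, or enolisation of the amide by the hindered aryllithium instead of addition. The fallback moves the acylation to the free phenol stage as an electrophilic substitution. It sets out from 14: MOM cleavage (HCl, MeOH, rt) should give 2-[(dimethylamino)methyl]-5-methoxybenzene-1,3-diol F3, whose two free ring positions are equivalent. Houben–Hoesch acylation of F3 with butanenitrile (ZnCl2, HCl gas, Et2O, 0 °C) should give the ketimine hydrochloride F4, 1-{3-[(dimethylamino)methyl]-2,4-dihydroxy-6-methoxyphenyl}butan-1-imine hydrochloride. Hydrolysis of F4 (H2O, 90 °C, then NaHCO3) comes back to the route at 17.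

## Further compounds

F1 | step 3 | 1-(2,4,6-trihydroxyphenyl)butan-1-one | CCCC(=O)c1c(O)cc(O)cc1O
F2 | step 8 | [3-butanoyl-2,6-dihydroxy-4-methoxyphenyl]methyl-trimethylammonium iodide | CCCC(=O)c1c(OC)cc(O)c(C[N+](C)(C)C)c1O.[I-]
F3 | step 6 | 2-[(dimethylamino)methyl]-5-methoxybenzene-1,3-diol | CN(C)Cc1c(O)cc(OC)cc1O
F4 | step 6 | 1-{3-[(dimethylamino)methyl]-2,4-dihydroxy-6-methoxyphenyl}butan-1-imine hydrochloride | CCCC(=N)c1c(OC)cc(O)c(CN(C)C)c1O.Cl
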